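The furan ring is the point of disconnection. Its C2, the lone carbon that links O1, C3 and C5 of the chroman, is supplied as the ylide carbon of a chroman-5-ylmethyl sulfonium salt. O1 and C3 belong to an ortho-quinone methide of the benzofuran benzene ring, released from an ortho-hydroxybenzyl trimethylammonium salt. One operation forms C2–C3 and O1–C2 and closes the dihydrofuran; dehydrogenation and MOM removal complete the target. The ammonium salt already carries the C7 1,1-dimethylallyl group (aromatic Claisen) and two MOM ethers. The sulfonium salt derives from a bromine-blocked dihydroxybenzoate, so the chroman ring fusion is unambiguous and the ester carbon becomes the ylide carbon.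

Key step: step 12

Assumption: the only stereocentre that appears, C2 of the dihydrofuran, is formed as a racemate and is removed by the dehydrogenation, so no stereocontrol is planned. MOM is methoxymethyl and MOMCl is chloromethyl methyl ether.

Step 1
Reactants: 1 phloroglucinol
Product: 2 3,5-bis(methoxymethoxy)phenol
Conditions: MOMCl (2.0 equiv), i-Pr2NEt, CH2Cl2/DMF, 0 °C → rt
Reagents that add atoms: chloromethyl methyl ether, COCCl
Why: Williamson-type O-alkylation of the phenoxide by the α-chloro ether, in which two equivalents should make the bis-ether the main component of a statistical mixture that is separable from mono- and tris-ether by chromatography.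

Step 2
Reactants: 2 3,5-bis(methoxymethoxy)phenol; 3 prenyl bromide
Product: 4 1,3-bis(methoxymethoxy)-5-[(3-methylbut-2-en-1-yl)oxy]benzene
Conditions: K2CO3, acetone, reflux
Reagents that add atoms: none
Why: Williamson ether synthesis, in which the single free phenol is O-alkylated by the primary allylic bromide under weakly basic conditions that leave the MOM acetals untouched.

Step 3
Reactants: 4 1,3-bis(methoxymethoxy)-5-[(3-methylbut-2-en-1-yl)oxy]benzene
Product: 6 3,5-bis(methoxymethoxy)-2-(2-methylbut-3-en-2-yl)phenol, via ortho-dienone 5 (not isolated)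
Conditions: PhNEt2, 190 °C, sealed tube, N2
Reagents that add atoms: none
Why: Aromatic Claisen rearrangement, in which the [3,3] shift delivers the allyl unit with allylic inversion to either of the two equivalent ortho carbons and enolisation of dienone 5 in the basic solvent should restore the phenol before a Cope shift or abnormal Claisen isomerisation can compete.

Step 4
Reactants: 6 3,5-bis(methoxymethoxy)-2-(2-methylbut-3-en-2-yl)phenol
Product: 7 2-[(dimethylamino)methyl]-3,5-bis(methoxymethoxy)-6-(2-methylbut-3-en-2-yl)phenol
Conditions: Me2NH (40% aq.), CH2O (37% aq., 1.05 equiv), EtOH, rt → 50 °C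
Reagents that add atoms: formaldehyde, C=O; dimethylamine, CNC
Why: Mannich reaction, in which the iminium ion hydrogen-bonded to the phenol is delivered to the one free ortho carbon, which is also less hindered than the para carbon between two MOM ethers, while the near-stoichiometric charge limits double aminomethylation.

Step 5
Reactants: 7 2-[(dimethylamino)methyl]-3,5-bis(methoxymethoxy)-6-(2-methylbut-3-en-2-yl)phenol
Product: 8 [2-hydroxy-4,6-bis(methoxymethoxy)-3-(2-methylbut-3-en-2-yl)benzyl]trimethylammonium iodide
Conditions: MeI, Et2O/MeCN, rt, dark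
Reagents that add atoms: iodomethane, CI
Why: Menshutkin quaternisation, in which the tertiary amine is far more nucleophilic than the neutral hindered phenol and the salt should precipitate and so be withdrawn from further reaction.

Step 6
Reactants: 9 methyl 4-bromo-3,5-dihydroxybenzoate; 10 2-methylbut-3-en-2-ol
Product: 12 methyl 8-bromo-7-hydroxy-2,2-dimethylchroman-5-carboxylate, via C-prenyl phenol 11 (not isolated)
Conditions: BF3·OEt2 (0.3 equiv), 10 (1.1 equiv, slow addition), 1,4-dioxane, rt → 60 °C
Reagents that add atoms: none
Why: Friedel–Crafts C-prenylation followed by acid-catalysed cycloetherification, in which the bromine blocks the carbon between the two hydroxyls so that the allyl cation can only attack one of the two equivalent carbons next to the ester, and the neighbouring phenol then adds in the Markovnikov sense to the trisubstituted alkene to close the chroman.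

Step 7
Reactants: 12 methyl 8-bromo-7-hydroxy-2,2-dimethylchroman-5-carboxylate
Product: 13 methyl 7-hydroxy-2,2-dimethylchroman-5-carboxylate
Conditions: H2 (1 atm), Pd/C, Et3N, MeOH, rt
Reagents that add atoms: none
Why: Catalytic hydrogenolysis (hydrodehalogenation) of the aryl C–Br bond with an amine to take up HBr, under which ester, phenol and chroman ring are inert.

Step 8
Reactants: 13 methyl 7-hydroxy-2,2-dimethylchroman-5-carboxylate
Product: 14 methyl 7-(methoxymethoxy)-2,2-dimethylchroman-5-carboxylate
Conditions: MOMCl, i-Pr2NEt, CH2Cl2, 0 °C → rt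
Reagents that add atoms: chloromethyl methyl ether, COCCl
Why: Williamson-type O-alkylation of the phenol, which installs the same acetal protecting group as on the other fragment so that one acid treatment can unmask all three phenols at the end.

Step 9
Reactants: 14 methyl 7-(methoxymethoxy)-2,2-dimethylchroman-5-carboxylate
Product: 15 [7-(methoxymethoxy)-2,2-dimethylchroman-5-yl]methanol
Conditions: LiAlH4, THF, 0 °C
Reagents that add atoms: none
Why: Hydride reduction of the aryl ester to the benzylic alcohol, a reaction in which acetal and ether groups do not take part.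

Step 10
Reactants: 15 [7-(methoxymethoxy)-2,2-dimethylchroman-5-yl]methanol
Product: 16 5-(bromomethyl)-7-(methoxymethoxy)-2,2-dimethylchroman
Conditions: CBr4, PPh3, CH2Cl2, 0 °C
Reagents that add atoms: carbon tetrabromide, BrC(Br)(Br)Br
Why: Appel reaction, in which bromide displaces the alkoxyphosphonium group at the primary benzylic carbon under neutral conditions that the MOM ether tolerates.

Step 11
Reactants: 16 5-(bromomethyl)-7-(methoxymethoxy)-2,2-dimethylchroman; 17 tetrahydrothiophene
Product: 18 1-{[7-(methoxymethoxy)-2,2-dimethylchroman-5-yl]methyl}tetrahydrothiophenium bromide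
Conditions: 17 (3 equiv), acetone, rt
Reagents that add atoms: none
Why: SN2 S-alkylation of the sulfide by the benzylic bromide, driven to completion because the sulfonium bromide should crystallise from acetone.

Step 12
Reactants: 8 [2-hydroxy-4,6-bis(methoxymethoxy)-3-(2-methylbut-3-en-2-yl)benzyl]trimethylammonium iodide; 18 1-{[7-(methoxymethoxy)-2,2-dimethylchroman-5-yl]methyl}tetrahydrothiophenium bromide
Product: 22 2-[7-(methoxymethoxy)-2,2-dimethylchroman-5-yl]-4,6-bis(methoxymethoxy)-7-(2-methylbut-3-en-2-yl)-2,3-dihydrobenzofuran (racemic at C2), via ortho-quinone methide 19 (not isolated), via sulfonium ylide 20 (not isolated), via betaine 21 (not isolated)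
Conditions: 18 (1.5 equiv), Cs2CO3 (3 equiv), MeCN, 40 °C, N2 sweep; 8 in MeCN/DMF added slowly
Reagents that add atoms: none
Why: Carbonate deprotonates the phenol of 8, whose phenoxide expels trimethylamine to give quinone methide 19, and it reversibly deprotonates the benzylic carbon of 18 to give the semi-stabilised ylide 20; the ylide carbon adds in a conjugate (1,4) manner to the exocyclic methylene of 19 (C2–C3), and the rearomatised phenoxide of betaine 21 then displaces tetrahydrothiophene from that same carbon (O1–C2). The closest known reaction type is the formal [4+1] annulation of ortho-quinone methides with sulfonium ylides to 2,3-dihydrobenzofurans. The dihydrofuran ring closes by a 5-exo-tet intramolecular SN2 displacement at the benzylic sulfonium carbon. C2 is the only new stereocentre; nothing in the substrate controls it, so it should form as a racemate, and it becomes planar in step 13. The step needs chemoselectivity for ylide capture over [4+2] dimerisation of 19 and over O-benzylation of the phenoxide by 18: slow addition of 8 to excess 18 and base keeps 19 dilute in the presence of ylide, and the 1,1-dimethylallyl group shields O1 from intermolecular alkylation. Regiochemistry follows from the order of bond formation, since the ylide carbon attacks carbon first and the oxygen can then only close onto the sulfonium-bearing carbon.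

Step 13
Reactants: 22 2-[7-(methoxymethoxy)-2,2-dimethylchroman-5-yl]-4,6-bis(methoxymethoxy)-7-(2-methylbut-3-en-2-yl)-2,3-dihydrobenzofuran
Product: 23 2-[7-(methoxymethoxy)-2,2-dimethylchroman-5-yl]-4,6-bis(methoxymethoxy)-7-(2-methylbut-3-en-2-yl)benzofuran
Conditions: DDQ (1.1 equiv), anhydrous 1,4-dioxane, rt → 60 °C
Reagents that add atoms: none
Why: Quinone dehydrogenation, in which hydride abstraction from the benzylic C3–H of the trioxygenated ring and loss of the C2 proton give the aromatic furan; the gain in aromaticity and the richer ring should favour this over oxidation of the chroman C4 methylene at close to one equivalent, and the 1,1-dimethylallyl group offers no allylic hydrogen.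

Step 14
Reactants: 23 2-[7-(methoxymethoxy)-2,2-dimethylchroman-5-yl]-4,6-bis(methoxymethoxy)-7-(2-methylbut-3-en-2-yl)benzofuran
Product: 24 2-(7-hydroxy-2,2-dimethylchroman-5-yl)-7-(2-methylbut-3-en-2-yl)benzofuran-4,6-diol (target)
Conditions: HCl in MeOH (about 1 M), 0 °C → rt
Reagents that add atoms: none
Why: Acid-catalysed acetal exchange with methanol removes the three MOM ethers, and with dilute acid at room temperature the monosubstituted alkene of the 1,1-dimethylallyl group should not be protonated, so cyclisation onto the neighbouring phenol is not expected.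

Compound list

1 | phloroglucinol (benzene-1,3,5-triol) | Oc1cc(O)cc(O)c1 | starting material
2 | 3,5-bis(methoxymethoxy)phenol | COCOc1cc(O)cc(OCOC)c1 | intermediate
3 | prenyl bromide (1-bromo-3-methylbut-2-ene) | CC(C)=CCBr | starting material
4 | 1,3-bis(methoxymethoxy)-5-[(3-methylbut-2-en-1-yl)oxy]benzene | COCOc1cc(OCC=C(C)C)cc(OCOC)c1 | intermediate
5 | 3,5-bis(methoxymethoxy)-6-(2-methylbut-3-en-2-yl)cyclohexa-2,4-dien-1-one (ortho-dienone, racemic, not isolated) | O=C1C=C(OCOC)C=C(OCOC)C1C(C)(C)C=C | intermediate
6 | 3,5-bis(methoxymethoxy)-2-(2-methylbut-3-en-2-yl)phenol | C=CC(C)(C)c1c(O)cc(OCOC)cc1OCOC | intermediate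
7 | 2-[(dimethylamino)methyl]-3,5-bis(methoxymethoxy)-6-(2-methylbut-3-en-2-yl)phenol | C=CC(C)(C)c1c(OCOC)cc(OCOC)c(CN(C)C)c1O | intermediate
8 | [2-hydroxy-4,6-bis(methoxymethoxy)-3-(2-methylbut-3-en-2-yl)benzyl]trimethylammonium iodide | C=CC(C)(C)c1c(OCOC)cc(OCOC)c(C[N+](C)(C)C)c1O.[I-] | intermediate
9 | methyl 4-bromo-3,5-dihydroxybenzoate | COC(=O)c1cc(O)c(Br)c(O)c1 | starting material
10 | 2-methylbut-3-en-2-ol | C=CC(C)(C)O | starting material
11 | methyl 4-bromo-3,5-dihydroxy-2-(3-methylbut-2-en-1-yl)benzoate (C-prenyl phenol, not isolated) | COC(=O)c1cc(O)c(Br)c(O)c1CC=C(C)C | intermediate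
12 | methyl 8-bromo-7-hydroxy-2,2-dimethylchroman-5-carboxylate | COC(=O)c1cc(O)c(Br)c2c1CCC(C)(C)O2 | intermediate
13 | methyl 7-hydroxy-2,2-dimethylchroman-5-carboxylate | COC(=O)c1cc(O)cc2c1CCC(C)(C)O2 | intermediate
14 | methyl 7-(methoxymethoxy)-2,2-dimethylchroman-5-carboxylate | COCOc1cc(C(=O)OC)c2c(c1)OC(C)(C)CC2 | intermediate
15 | [7-(methoxymethoxy)-2,2-dimethylchroman-5-yl]methanol | COCOc1cc(CO)c2c(c1)OC(C)(C)CC2 | intermediate
16 | 5-(bromomethyl)-7-(methoxymethoxy)-2,2-dimethylchroman | COCOc1cc(CBr)c2c(c1)OC(C)(C)CC2 | intermediate
17 | tetrahydrothiophene | C1CCSC1 | starting material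
18 | 1-{[7-(methoxymethoxy)-2,2-dimethylchroman-5-yl]methyl}tetrahydrothiophenium bromide | COCOc1cc(C[S+]2CCCC2)c2c(c1)OC(C)(C)CC2.[Br-] | intermediate
19 | 6-methylidene-3,5-bis(methoxymethoxy)-2-(2-methylbut-3-en-2-yl)cyclohexa-2,4-dien-1-one (ortho-quinone methide, not isolated) | C=CC(C)(C)C1=C(OCOC)C=C(OCOC)C(=C)C1=O | intermediate
20 | tetrahydrothiophenium [7-(methoxymethoxy)-2,2-dimethylchroman-5-yl]methylide (sulfonium ylide, not isolated) | COCOc1cc([CH-][S+]2CCCC2)c2c(c1)OC(C)(C)CC2 | intermediate
21 | 2-{2-[7-(methoxymethoxy)-2,2-dimethylchroman-5-yl]-2-(tetrahydrothiophenium-1-yl)ethyl}-3,5-bis(methoxymethoxy)-6-(2-methylbut-3-en-2-yl)phenolate (betaine, racemic, not isolated) | C=CC(C)(C)c1c(OCOC)cc(OCOC)c(CC([S+]2CCCC2)c2cc(OCOC)cc3c2CCC(C)(C)O3)c1[O-] | intermediate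
22 | 2-[7-(methoxymethoxy)-2,2-dimethylchroman-5-yl]-4,6-bis(methoxymethoxy)-7-(2-methylbut-3-en-2-yl)-2,3-dihydrobenzofuran (racemic at C2) | C=CC(C)(C)c1c(OCOC)cc(OCOC)c2c1OC(c1cc(OCOC)cc3c1CCC(C)(C)O3)C2 | intermediate
23 | 2-[7-(methoxymethoxy)-2,2-dimethylchroman-5-yl]-4,6-bis(methoxymethoxy)-7-(2-methylbut-3-en-2-yl)benzofuran | C=CC(C)(C)c1c(OCOC)cc(OCOC)c2cc(-c3cc(OCOC)cc4c3CCC(C)(C)O4)oc12 | intermediate
24 | 2-(7-hydroxy-2,2-dimethylchroman-5-yl)-7-(2-methylbut-3-en-2-yl)benzofuran-4,6-diol (achiral) | C=CC(C)(C)c1c(O)cc(O)c2cc(-c3cc(O)cc4c3CCC(C)(C)O4)oc12 | target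

Total step count: 14 (steps 1–5 for the ammonium salt, steps 6–11 for the sulfonium salt, steps 12–14 in common).
Longest linear sequence: 9 steps (steps 6–14, from methyl 4-bromo-3,5-dihydroxybenzoate 9).

Steps most likely to fail

Step 12. The quinone methide may dimerise, or be recaptured by trimethylamine or tetrahydrothiophene, faster than the low stationary concentration of ylide can trap it. The ylide may also be lost by sigmatropic rearrangement, or the sulfonium salt may simply benzylate the phenoxide. The fallback is an intramolecular Wittig benzofuran synthesis; it sets out from 8 and 14 and comes back to the route at 23, so that step 13 is bypassed as well. Ammonium iodide 8 would be heated with PPh3 in MeCN to give [2-hydroxy-4,6-bis(methoxymethoxy)-3-(2-methylbut-3-en-2-yl)benzyl]triphenylphosphonium iodide F1, the amine being exchanged for the phosphine by way of the same quinone methide. Ester 14 would be saponified (LiOH, THF/H2O) to 7-(methoxymethoxy)-2,2-dimethylchroman-5-carboxylic acid F2 and converted with 1-chloro-N,N,2-trimethylprop-1-en-1-amine in CH2Cl2 under neutral conditions into 7-(methoxymethoxy)-2,2-dimethylchroman-5-carbonyl chloride F3. F1, F3 and Et3N in toluene at reflux should give the O-aroyl phosphonium salt F4, whose ylide closes onto the ester carbonyl to give 23.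

Step 13. Hydride abstraction may also take place at the chroman C4 methylene, which is activated by the ortho ring oxygen and the para MOM ether. That would lead to over-oxidation to a chromene or, with less oxidant, to incomplete conversion. The fallback carries the oxidation level in the electrophile, so that a dehydration replaces the dehydrogenation; it sets out from 6 and 18 and comes back at 23. Phenol 6 would be formylated at its free ortho carbon through the magnesium phenoxide (MgCl2, Et3N, paraformaldehyde, MeCN, reflux) to give 2-hydroxy-4,6-bis(methoxymethoxy)-3-(2-methylbut-3-en-2-yl)benzaldehyde F5. The ylide from 18 (Cs2CO3, MeCN) should add to the aldehyde, and phenoxide displacement of the sulfide should give 2-[7-(methoxymethoxy)-2,2-dimethylchroman-5-yl]-4,6-bis(methoxymethoxy)-7-(2-methylbut-3-en-2-yl)-2,3-dihydrobenzofuran-3-ol F6 as a mixture of racemic diastereomers. Catalytic pyridinium p-toluenesulfonate in toluene at 60 °C should dehydrate F6 to 23 through the benzylic cation.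

Step 6. Alkylation next to the ester on a ring deactivated by ester and bromine may be sluggish. A second annulation with the remaining phenol, or O-alkylation, may compete. The fallback builds the pyran ring by condensation and electrocyclisation in place of cation chemistry; it sets out from 9 and comes back at 13. Compound 9 and 3-methylbut-2-enal with catalytic ethylenediammonium diacetate in toluene at reflux should give methyl 8-bromo-7-hydroxy-2,2-dimethyl-2H-chromene-5-carboxylate F7 (Knoevenagel-type condensation, then oxa-6π electrocyclisation; the bromine again leaves only the carbons next to the ester). Hydrogenation (H2, Pd/C, Et3N, MeOH) should then reduce the C3–C4 alkene and the C–Br bond in one operation to give 13.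

Further compounds

F1 | step 12 | [2-hydroxy-4,6-bis(methoxymethoxy)-3-(2-methylbut-3-en-2-yl)benzyl]triphenylphosphonium iodide | C=CC(C)(C)c1c(OCOC)cc(OCOC)c(C[P+](c2ccccc2)(c2ccccc2)c2ccccc2)c1O.[I-]
F2 | step 12 | 7-(methoxymethoxy)-2,2-dimethylchroman-5-carboxylic acid | COCOc1cc(C(=O)O)c2c(c1)OC(C)(C)CC2
F3 | step 12 | 7-(methoxymethoxy)-2,2-dimethylchroman-5-carbonyl chloride | COCOc1cc(C(=O)Cl)c2c(c1)OC(C)(C)CC2
F4 | step 12 | {2-[7-(methoxymethoxy)-2,2-dimethylchroman-5-carbonyloxy]-4,6-bis(methoxymethoxy)-3-(2-methylbut-3-en-2-yl)benzyl}triphenylphosphonium iodide | C=CC(C)(C)c1c(OCOC)cc(OCOC)c(C[P+](c2ccccc2)(c2ccccc2)c2ccccc2)c1OC(=O)c1cc(OCOC)cc2c1CCC(C)(C)O2.[I-]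
F5 | step 13 | 2-hydroxy-4,6-bis(methoxymethoxy)-3-(2-methylbut-3-en-2-yl)benzaldehyde | C=CC(C)(C)c1c(OCOC)cc(OCOC)c(C=O)c1O
F6 | step 13 | 2-[7-(methoxymethoxy)-2,2-dimethylchroman-5-yl]-4,6-bis(methoxymethoxy)-7-(2-methylbut-3-en-2-yl)-2,3-dihydrobenzofuran-3-ol (racemic, both diastereomers) | C=CC(C)(C)c1c(OCOC)cc(OCOC)c2c1OC(c1cc(OCOC)cc3c1CCC(C)(C)O3)C2O
F7 | step 6 | methyl 8-bromo-7-hydroxy-2,2-dimethyl-2H-chromene-5-carboxylate | COC(=O)c1cc(O)c(Br)c2c1C=CC(C)(C)O2
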